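Take two questions to this flask, and see that the readings speak to the first: they list target and crystals, but no dissolved gas.

common to all: gas phase 25 mM (held)

| run | starting material | remark | time |
|---|---|---|---|
| west | 0.13 M | run made earlier |  |
| south-east | 0.30 M | run made earlier |  |
| flask | 0.20 M |  | 1.0 h |

- west (time / min: target / %, crystals / %): 12.0: 10, 0; 25.0: 25, 13; 40.0: 31, 23; 50.0: 40, 27
- south-east (time / min: target / %, crystals / %): 4.00: 4, 0; 8.00: 5, 1; 20.0: 18, 12; 50.0: 43, 36

(scatter of a reading: 2 percentage points)

* how much target and crystals together there is at 1.0 h, in percent of the starting material charged
* concentration of dissolved gas in solution at 1.0 h, in percent of saturation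

- what is said of target includes crystals
- crystals is a solid; its amount is given per volume of the solution
- at the start none of the gas phase is in solution

Solve the short end first: none of the gas phase is in solution at the start, so read no rate from the first minutes. Then solve the long end: as starting material thins, assume the gain thins with it, which is pseudo-first-order behaviour. Join the ends with y = 1 − exp(−k′t).

Read k′ from the last readings, at 50.0 min. The west run, charged with 0.13 M, stands at 40%, and the south-east run, charged with 0.30 M, stands at 43%. Those readings differ by 3 percentage points against a scatter of 2 points, so treat the charge as not mattering. Their mean gives 0.0107 min⁻¹ for the appearance constant k′, the fractional gain of target per minute. My reckoning for this flask at 1.0 h is then 47.5%. It gives no separate figure for [dissolved gas], so I commit to none.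

The forecast says 46%, slightly under mine, and 96% of saturation, on the ground that “gas transfer is not limiting and dissolved gas stays near saturation”.

The flask gives 47.5%, and [dissolved gas] stands at 80.1% of saturation, 16 points under the forecast. Now use k′ once more: exp(−k′t) puts the starting material left at 52.5%, more than the 45.6% this flask holds. That gap of 7 points is about the size of the 6.93% of over-reacted product. Read k′ as the net appearance of target, not as the loss of starting material.

    dissolved gas ⇌ dormant form (K = 160, k = 0.00634 min⁻¹)
    starting material + dissolved gas → target (k = 0.729 L mol⁻¹ min⁻¹)
    dissolved gas + target → over-reacted product (k = 0.803 L mol⁻¹ min⁻¹)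
    gas phase ⇌ dissolved gas, rate k4*(csat - [dissolved gas]) (kL = 0.355 min⁻¹)
    crystals ⇌ target, rate k5*(cs5 - [target]) while solid is left; crystals form when [target] > cs5 (solubility = 15.0 mM, k = 0.766 min⁻¹)

Run the same reckoning on the neighbour flask stopped at 40 min: k′ gives 34.8%, and the computed neighbour holds 35.1%.

(The data come from a simulation on assumed constants.)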